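## Retrosynthetic overview

- **Pyranone ring (formed last):** remove the 7-O-silyl group, then disconnect C4–C4a (arene acylation) and C2–C3 (1,2-shift) back to an α-diazoketone. A light-driven Wolff shift (retention) gives a ketene that is closed onto the resorcinol ring in the same operation.
- **C2–O1:** Mitsunobu inversion of an (R)-mandelate with mono-silylated resorcinol.
- **Chromene ring (formed first):** DDQ cyclisation of a 3,5-diprenylphenol; both prenyl groups come from a double Stille coupling on the diiodophenol.
- **Stereocentre:** bought in (R)-4-hydroxymandelic acid, inverted once (Mitsunobu) and retained in the Wolff shift, giving (2R).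
- **Ring order:** chromene pyran ring, then chromanone ring; both benzene rings are purchased.

Assumption: the target SMILES is read as the (2R)-flavanone, and enantiopure (R)-4-hydroxymandelic acid is taken to be a purchasable chiral-pool acid.

## Route

**Step 1**
Reactants: 1, (R)-4-hydroxymandelic acid
Product: 2, methyl (2R)-2-hydroxy-2-(4-hydroxyphenyl)acetate
Conditions: MeOH, AcCl (0.2 equiv), 0 °C → rt
Reagents that add atoms: methanol, CO
Why: Fischer esterification under mild acid; the stereocentre is not touched, and the α-carboxyl group disfavours benzylic ionisation.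

**Step 2**
Reactants: 2, methyl (2R)-2-hydroxy-2-(4-hydroxyphenyl)acetate
Product: 3, methyl (2R)-2-hydroxy-2-(4-hydroxy-3,5-diiodophenyl)acetate
Conditions: NIS (2.1 equiv), TsOH·H2O (10 mol %), MeCN, 0 °C → rt
Reagents that add atoms: N-iodosuccinimide, O=C1CCC(=O)N1I
Why: Electrophilic aromatic iodination goes to the two positions ortho to the phenol OH (para is blocked), under non-basic conditions that cannot epimerise the α-hydroxy ester.

**Step 3**
Reactants: 3, methyl (2R)-2-hydroxy-2-(4-hydroxy-3,5-diiodophenyl)acetate; 4, tributyl(3-methylbut-2-en-1-yl)stannane (2.6 equiv)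
Product: 5, methyl (2R)-2-hydroxy-2-[4-hydroxy-3,5-bis(3-methylbut-2-en-1-yl)phenyl]acetate
Conditions: Pd(PPh3)4 (10 mol %), DMF, 90 °C; aq. KF work-up
Reagents that add atoms: reactant 4, tributyl(prenyl)stannane, CCCC[Sn](CCCC)(CCCC)CC=C(C)C
Why: Double Stille coupling; reductive elimination at the unsubstituted allyl terminus gives the linear prenyl groups, and the neutral conditions tolerate the free phenol and leave the stereocentre intact.

**Step 4**
Reactants: 5, methyl (2R)-2-hydroxy-2-[4-hydroxy-3,5-bis(3-methylbut-2-en-1-yl)phenyl]acetate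
Product: 6, methyl (2R)-2-[2,2-dimethyl-8-(3-methylbut-2-en-1-yl)-2H-chromen-6-yl]-2-hydroxyacetate
Conditions: DDQ (1.1 equiv), toluene, rt
Reagents that add atoms: none
Why: DDQ dehydrogenative cyclisation of an o-prenylphenol (hydride abstraction to the o-quinone methide, then oxa-6π electrocyclisation); the two prenyls are equivalent so only one chromene can form, and the ester-deactivated carbinol C–H is a much poorer hydride donor.

**Step 5**
Reactants: 6, methyl (2R)-2-[2,2-dimethyl-8-(3-methylbut-2-en-1-yl)-2H-chromen-6-yl]-2-hydroxyacetate; 7, 3-[(tert-butyldimethylsilyl)oxy]phenol (1.2 equiv)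
Product: 8, methyl (2S)-2-{3-[(tert-butyldimethylsilyl)oxy]phenoxy}-2-[2,2-dimethyl-8-(3-methylbut-2-en-1-yl)-2H-chromen-6-yl]acetate
Conditions: PPh3, DIAD, toluene, 0 °C → rt
Reagents that add atoms: reactant 7, Oc1cccc(O[Si](C)(C)C(C)(C)C)c1
Why: Mitsunobu etherification of an α-hydroxy ester forms O1–C2 by SN2 inversion (R → S), because the adjacent ester suppresses SN1 ionisation despite the electron-rich aryl group.

**Step 6**
Reactants: 8, methyl (2S)-2-{3-[(tert-butyldimethylsilyl)oxy]phenoxy}-2-[2,2-dimethyl-8-(3-methylbut-2-en-1-yl)-2H-chromen-6-yl]acetate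
Product: 9, (2S)-2-{3-[(tert-butyldimethylsilyl)oxy]phenoxy}-2-[2,2-dimethyl-8-(3-methylbut-2-en-1-yl)-2H-chromen-6-yl]acetic acid
Conditions: Me3SnOH (4 equiv), 1,2-dichloroethane, 70 °C; dilute KHSO4 work-up
Reagents that add atoms: trimethyltin hydroxide, C[Sn](C)(C)O (supplies the carboxylic OH oxygen)
Why: Near-neutral trimethyltin hydroxide ester hydrolysis avoids α-epimerisation of the aryl(aryloxy)acetate and is expected to spare the aryl silyl ether, which aqueous hydroxide would cleave.

**Step 7**
Reactants: 9, (2S)-2-{3-[(tert-butyldimethylsilyl)oxy]phenoxy}-2-[2,2-dimethyl-8-(3-methylbut-2-en-1-yl)-2H-chromen-6-yl]acetic acid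
Product: 10, (3S)-3-{3-[(tert-butyldimethylsilyl)oxy]phenoxy}-1-diazo-3-[2,2-dimethyl-8-(3-methylbut-2-en-1-yl)-2H-chromen-6-yl]propan-2-one
Conditions: i-BuOCOCl, N-methylmorpholine (1.05 equiv each), THF, −20 °C; then CH2N2 (3 equiv), Et2O, −20 → 0 °C
Reagents that add atoms: diazomethane, C=[N+]=[N-]
Why: Arndt–Eistert acylation of diazomethane through the mixed anhydride; the weak base and low temperature avoid ketene formation or enolisation at the stereocentre.

**Step 8**
Reactants: 10, (3S)-3-{3-[(tert-butyldimethylsilyl)oxy]phenoxy}-1-diazo-3-[2,2-dimethyl-8-(3-methylbut-2-en-1-yl)-2H-chromen-6-yl]propan-2-one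
Product: 11, (2R)-7-[(tert-butyldimethylsilyl)oxy]-2-[2,2-dimethyl-8-(3-methylbut-2-en-1-yl)-2H-chromen-6-yl]chroman-4-one
Conditions: hν (405 nm LEDs), CH2Cl2 (0.01 M), −40 °C; then CF3CO2H (1.1 equiv), −40 °C → rt; cold aq. NaHCO3 work-up
Reagents that add atoms: none
Why: Proposed new method: photochemical Wolff rearrangement intercepted by a Brønsted-acid-shuttled intramolecular ketene Friedel–Crafts acylation — 405 nm light (absorbed by the diazoketone, not the chromene) expels N2 and the stereogenic carbon migrates with retention to form C2–C3 and a ketene, TFA (added only after N2 loss so it cannot protonate the diazoketone) then adds to the ketene to give the acyl trifluoroacetate, and the tethered ring attacks it at the carbon para to OTBS and ortho to O1 (the site flanked by both oxygens is blocked by the bulky silyl ether) to form C4–C4a and release TFA, giving the (2R)-flavanone (descriptor changes S → R only through CIP priorities); the closest known reactions are the Arndt–Eistert photo-Wolff with retention, ketene plus carboxylic acid giving mixed anhydrides, and TFAA-mediated cyclisation of 3-aryloxypropanoic acids to chroman-4-ones.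

**Step 9**
Reactants: 11, (2R)-7-[(tert-butyldimethylsilyl)oxy]-2-[2,2-dimethyl-8-(3-methylbut-2-en-1-yl)-2H-chromen-6-yl]chroman-4-one
Product: 12, ent-abyssinone III, (2R)-7-hydroxy-2-[2,2-dimethyl-8-(3-methylbut-2-en-1-yl)-2H-chromen-6-yl]chroman-4-one
Conditions: Et3N·3HF (3 equiv), THF, 0 °C → rt
Reagents that add atoms: none
Why: Fluoride-mediated cleavage of the aryl silyl ether (the para-acyl phenoxide is a good leaving group from silicon) under mildly acidic, base-free conditions, so the flavanone cannot open to the chalcone by retro-oxa-Michael and C2 is not racemised; the prenyl and chromene alkenes are untouched.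

## Compound list

1 | (R)-4-hydroxymandelic acid | O[C@@H](C(=O)O)c1ccc(O)cc1 | starting material
2 | methyl (2R)-2-hydroxy-2-(4-hydroxyphenyl)acetate | O[C@@H](C(=O)OC)c1ccc(O)cc1 | intermediate
3 | methyl (2R)-2-hydroxy-2-(4-hydroxy-3,5-diiodophenyl)acetate | O[C@@H](C(=O)OC)c1cc(I)c(O)c(I)c1 | intermediate
4 | tributyl(3-methylbut-2-en-1-yl)stannane | CCCC[Sn](CCCC)(CCCC)CC=C(C)C | starting material
5 | methyl (2R)-2-hydroxy-2-[4-hydroxy-3,5-bis(3-methylbut-2-en-1-yl)phenyl]acetate | O[C@@H](C(=O)OC)c1cc(CC=C(C)C)c(O)c(CC=C(C)C)c1 | intermediate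
6 | methyl (2R)-2-[2,2-dimethyl-8-(3-methylbut-2-en-1-yl)-2H-chromen-6-yl]-2-hydroxyacetate | O[C@@H](C(=O)OC)c1cc(CC=C(C)C)c2OC(C)(C)C=Cc2c1 | intermediate
7 | 3-[(tert-butyldimethylsilyl)oxy]phenol | Oc1cccc(O[Si](C)(C)C(C)(C)C)c1 | starting material
8 | methyl (2S)-2-{3-[(tert-butyldimethylsilyl)oxy]phenoxy}-2-[2,2-dimethyl-8-(3-methylbut-2-en-1-yl)-2H-chromen-6-yl]acetate | CC(C)(C)[Si](C)(C)Oc1cccc(O[C@H](C(=O)OC)c2cc(CC=C(C)C)c3OC(C)(C)C=Cc3c2)c1 | intermediate
9 | (2S)-2-{3-[(tert-butyldimethylsilyl)oxy]phenoxy}-2-[2,2-dimethyl-8-(3-methylbut-2-en-1-yl)-2H-chromen-6-yl]acetic acid | CC(C)(C)[Si](C)(C)Oc1cccc(O[C@H](C(=O)O)c2cc(CC=C(C)C)c3OC(C)(C)C=Cc3c2)c1 | intermediate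
10 | (3S)-3-{3-[(tert-butyldimethylsilyl)oxy]phenoxy}-1-diazo-3-[2,2-dimethyl-8-(3-methylbut-2-en-1-yl)-2H-chromen-6-yl]propan-2-one | CC(C)(C)[Si](C)(C)Oc1cccc(O[C@H](C(=O)C=[N+]=[N-])c2cc(CC=C(C)C)c3OC(C)(C)C=Cc3c2)c1 | intermediate
11 | (2R)-7-[(tert-butyldimethylsilyl)oxy]-2-[2,2-dimethyl-8-(3-methylbut-2-en-1-yl)-2H-chromen-6-yl]chroman-4-one | CC(C)=CCc1cc([C@H]2CC(=O)c3ccc(O[Si](C)(C)C(C)(C)C)cc3O2)cc2c1OC(C)(C)C=C2 | intermediate
12 | ent-abyssinone III, (2R)-7-hydroxy-2-[2,2-dimethyl-8-(3-methylbut-2-en-1-yl)-2H-chromen-6-yl]chroman-4-one | CC(C)=CCc1cc([C@H]2CC(=O)c3ccc(O)cc3O2)cc2c1OC(C)(C)C=C2 | target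

## Summary

Total step count: 9. Longest linear sequence: 9, from (R)-4-hydroxymandelic acid (compounds 4 and 7 are purchased). Steps 8 and 9 can be telescoped by adding the fluoride source to the crude acylation mixture, but they are counted separately here.

Three steps most likely to fail:

1. **Step 8 (proposed new photo-Wolff / ketene Friedel–Crafts cascade).** Risks are ketene dimerisation, acid-induced ionisation of the benzylic aryl ether, or closure at the carbon between the two oxygens. Fallback (known chemistry): run the Wolff rearrangement of 10 in THF/H2O to isolate the homologated (R)-3-aryl-3-aryloxypropanoic acid, then close the ring by a conventional intramolecular Friedel–Crafts acylation (TFAA, or acid chloride with SnCl4 at −78 °C) to reach 11, and desilylate as in step 9.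

2. **Step 4 (DDQ chromene formation).** Risk is competing oxidation of the p-oxygenated benzylic carbinol or of the second prenyl group. Fallback: build the chromene without an oxidant. Mono-iodinate 2 and prenylate once, O-alkylate the phenol with 3-chloro-3-methylbut-1-yne (CuCl2 cat., DBU), then heat the aryl propargyl ether (Claisen, 1,5-H shift, oxa-6π closure) to reach 6.

3. **Step 3 (double Stille prenylation).** Risks are incomplete second coupling, protodeiodination, or branched (reverse-prenyl) isomers. Fallback: install the prenyl groups on non-iodinated 2 by sigmatropic chemistry. Pd(0)-catalysed O-alkylation of the phenol with tert-butyl 2-methylbut-3-en-2-yl carbonate gives the 1,1-dimethylallyl ether, and a thermal aromatic Claisen rearrangement delivers the linear o-prenylphenol. This is done twice, or once and combined with the propargyl-ether chromene construction above.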